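A small charge of pre-initiator, 0.0250 equivalents in autumn and 0.0150 in dawn, met the free monomer in the two flasks you asked me about.

common to all: free monomer 0.20 M

|  | pre-initiator | remark | time |
|---|---|---|---|
| blue | 3.7 mM | run made earlier |  |
| violet | 5.6 mM | run made earlier |  |
| autumn | 5.0 mM |  | 6.0 min |
| dawn | 3.0 mM |  | 6.0 min |

- blue (time / min: monomer in chains / %, free monomer / %): 0.500: 2.7, 96.4; 0.833: 5.5, 93.5; 1.50: 6.6, 93.0; 3.00: 8.5, 91.9; 6.00: 6.9, 91.0
- violet (time / min: monomer in chains / %, free monomer / %): 0.500: 3.5, 95.5; 1.50: 9.6, 87.1; 3.00: 9.9, 86.8; 4.00: 11.0, 85.8; 6.00: 11.0, 86.6

(each reading ± 0.5 percentage points)

* which of the two ends with the longer chains by the average number of monomer units in a chain (chains begun, living or dead) ("neither" if they lie within 10%) (autumn / dawn / neither)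
* average number of monomer units in a chain (chains begun, living or dead) at the end, autumn
* average number of monomer units in a chain (chains begun, living or dead) at the end, dawn

- the average divides the monomer in chains by the number of chains begun, living and dead together
- the numbers in the tables scatter by 0.5 percentage points (one standard deviation)
- the earlier runs do not show the number of chains; that part of a forecast is a guess

You wanted a quick number, so I replaced each curve by its mean. In blue and violet the monomer in chains looked flat from 1.50 min, so I averaged the readings from there on and divided by the equivalents charged:

blue: 3.96

violet: 3.71

mean of the two: 3.83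

I called the monomer in chains on the flat part, per equivalent of pre-initiator charged, the partition ratio. The mean cost me little: blue and violet parted by 0.259, less than 10% of the ratio. The earlier runs showed no chain count, so reading this ratio as a length was my guess that each pre-initiator began one chain. On that guess I expected these uptakes:

autumn: 9.59%

dawn: 5.75%

Both flasks then had the same length, 3.83, and I said neither.

Your forecast was neither, with 4.4 for autumn and 4.8 for dawn, and it moved its lengths upward on the note “Incomplete initiation would lengthen both”. We shared the verdict and differed on the lengths, partly through that shift, which I did not make, and partly through the uptake: the forecast took 6.5% for dawn where I expected 5.75%.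

The flask gave neither, with 3.85 in autumn and 3.87 in dawn.

    pre-initiator → initiator (k = 0.0640 s⁻¹)
    living end + free monomer → dead end (k = 0.230 M⁻¹ s⁻¹)
    monomer in chains + living end → free monomer + living end, rate k3*[living end] as long as [monomer in chains] is above zero (k = 0.0290 s⁻¹)
    free monomer + living end → monomer in chains + living end, rate k4*[living end]*[free monomer] (k = 0.810 M⁻¹ s⁻¹)
    free monomer + initiator → living end + monomer in chains (k = 0.430 M⁻¹ s⁻¹)

In autumn the pre-initiator ended at 0% of its charge, and dead end stood at 2.50% of the free monomer charged, matching the equivalents; the final 9.62% of monomer in chains over those equivalents gave 3.85. Removing the path from living end and free monomer to dead end took dawn from 3.87 to 30.8. For the neighbour of autumn charged with 0.0425 equiv of pre-initiator, the ratio called for 16.3%, and that flask held 16.2% of monomer in chains at length 3.81.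

The runs stem from a simulated flask with made-up constants; scatter was added.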